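**Retrosynthetic overview**
1. The C40 bis(hydrogen sulfate) comes from the C2-symmetric 3,4,3′,4′-tetrol by sulfation of the equatorial 4- and 4′-hydroxyls (the axial 3-hydroxyls stay free). The tetrol comes from a double Wittig reaction of two C15 phosphonium salts with the C10 trienedial.
2. The C15 salt comes from a C10 ring aldehyde by Horner–Wadsworth–Emmons extension with a C5 phosphonate, reduction and salt formation.
3. The cyclohexane ring, the only ring type, is made once, before any chain building, by an enantioselective Diels–Alder reaction. 3-Methylbut-2-enal supplies C1 (the CMe2 carbon) and C6 with its formyl carbon; a 2-silyloxy-3-acyloxy-penta-1,3-diene from pentane-2,3-dione supplies C2–C5 with both oxygens and the C5 methyl.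
4. Enabling feature: in the ring the side chain at C6 is para to the C3 oxygen and ortho to the C5 methyl, and the vicinal C3/C4 oxygens sit where the double bond of such an adduct lies. Bonds C1–C2 and C5–C6 therefore form together with matched regiochemistry, and the enediol diether left at C3=C4 lets C4 be set by protonation and C3 by hydride.

Key step: step 3

Remark 1: carotenoid numbering is used for the ring (C1 = CMe2, C2 = CH2, C3 = CHOH, C4 = CHOSO3H, C5 = CHMe, C6 = CH carrying the polyene).
Remark 2 (assumption): the target is drawn as the free bis(hydrogen sulfate), so the last step protonates the isolated ammonium salt; the free acid should be kept cold, dilute and in the dark.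
Remark 3 (assumption): the (R)-oxazaborolidine in step 3 is chosen from the usual binding model (aldehyde on boron, formyl C–H···O contact, one phenyl shielding the rear face); if the sense of induction on this untested enal class is opposite, the mirror-image catalyst is used.

Step 1
Reactants: 1 pentane-2,3-dione
Product: 2 (Z)-4-oxopent-2-en-3-yl pivalate
Conditions: t-BuCOCl, Et3N, 4-(dimethylamino)pyridine (cat.), CH2Cl2, 0 °C → rt
Reagents that add atoms: pivaloyl chloride, CC(C)(C)C(=O)Cl
Why: O-acylation of the more substituted, conjugated enol of a 1,2-diketone (diosphenol ester formation) should give the enol ester with methyl and acetyl trans, the geometry that avoids allylic strain; no stereocentre is formed.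

Step 2
Reactants: 2 (Z)-4-oxopent-2-en-3-yl pivalate
Product: 3 (Z)-2-[(triisopropylsilyl)oxy]penta-1,3-dien-3-yl pivalate
Conditions: i-Pr3SiOSO2CF3, Et3N, CH2Cl2, 0 °C
Reagents that add atoms: triisopropylsilyl trifluoromethanesulfonate, CC(C)[Si](OS(=O)(=O)C(F)(F)F)(C(C)C)C(C)C
Why: soft enolisation and O-silylation of the methyl ketone (silyl dienol ether formation) should give the cross-conjugated 2-silyloxydiene with the enol ester geometry retained, so the terminal methyl sits outside.

Step 3
Reactants: 3 (Z)-2-[(triisopropylsilyl)oxy]penta-1,3-dien-3-yl pivalate; 4 3-methylbut-2-enal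
Product: 5 (1S,2R)-2,6,6-trimethyl-3-(pivaloyloxy)-4-[(triisopropylsilyl)oxy]cyclohex-3-ene-1-carbaldehyde (formyl and 2-methyl cis; 5R,6S in carotenoid numbering)
Conditions: (R)-3,3-diphenyl-1-(2-methylphenyl)tetrahydro-1H,3H-pyrrolo[1,2-c][1,3,2]oxazaborole (20 mol %) protonated with HN(SO2CF3)2 (16 mol %), 3 (1.5 equiv), CH2Cl2, −78 → −40 °C; Et3N quench; chromatography on Et3N-deactivated silica to remove any trans (exo) adduct
Reagents that add atoms: none
Why: Proposed new method: the boron-bound s-trans enal is attacked at its β-carbon (the future C1) by the CH2 terminus of the diene, which carries the largest HOMO coefficient because the 2-silyloxy group and the terminal methyl reinforce each other while the 3-pivaloyloxy group is only a weak donor, and the bond from the enal α-carbon (C6) to the methyl-bearing terminus (C5) follows in a concerted but strongly asynchronous [4π+2π] cycloaddition, in the limit a Mukaiyama–Michael addition followed by 6-endo-trig closure of the boron enolate onto the silyloxyallyl cation. The closest known reaction types are the oxazaborolidinium-catalysed enantioselective Diels–Alder reactions of 2-silyloxydienes with α- or β-monosubstituted enals and the acid-promoted cycloadditions of silyloxydienes to β,β-disubstituted enones; enantioselective catalysis on a β,β-dialkyl enal is the new element. The cyclohexene ring closes suprafacially on both partners through the endo transition state, so the outside methyl of the diene and the formyl group end up cis, which fixes the relative configuration of C5 and C6. The absolute configuration is set by the catalyst, whose phenyl group shields one face of the coordinated enal so that the diene adds to the open face. The step needs 1,4- over 1,2-addition, one regiochemistry, endo over exo and one enal face: the bulky triisopropylsilyl group and the boron-blocked carbonyl disfavour aldol-type attack, the matched donor pattern secures regiochemistry, and removal of any exo adduct before step 4 ensures that the later epimerisation at C6 cannot erode the enantiomeric purity carried by C5.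

Step 4
Reactants: 5 (1S,2R)-cis aldehyde
Product: 6 (1R,2R)-2,6,6-trimethyl-3-(pivaloyloxy)-4-[(triisopropylsilyl)oxy]cyclohex-3-ene-1-carbaldehyde (formyl and 2-methyl trans; 5R,6R)
Conditions: 1,8-diazabicyclo[5.4.0]undec-7-ene (0.3 equiv), toluene, rt → 40 °C; chromatography, recycling of recovered 5
Reagents that add atoms: none
Why: reversible deprotonation of the formyl α-C–H (base-mediated epimerisation) should move the formyl group to the equatorial position trans to the methyl, which is held pseudo-equatorial by the syn-axial methyl of the gem-dimethyl carbon; C5 is not acidic and stays untouched.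

Step 5
Reactants: 6 (1R,2R)-trans aldehyde; 7 ethyl (E)-4-(diethoxyphosphoryl)-3-methylbut-2-enoate (the commercial E/Z mixture serves, since the anion is delocalised)
Product: 8 ethyl (2E,4E)-3-methyl-5-[(1R,2R)-2,6,6-trimethyl-3-(pivaloyloxy)-4-[(triisopropylsilyl)oxy]cyclohex-3-en-1-yl]penta-2,4-dienoate
Conditions: 7, LiN(SiMe3)2, THF, −78 °C; then 6, −78 → 0 °C
Reagents that add atoms: none
Why: Horner–Wadsworth–Emmons olefination with the vinylogous phosphonate anion should give the E-configured new double bond under thermodynamic control, as on other 2,2,6-trimethylcyclohexanecarbaldehydes; the stabilised anion should leave the hindered enol pivalate and the silyl enol ether alone.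

Step 6
Reactants: 8 dienoate with enediol diether
Product: 9 ethyl (2E,4E)-3-methyl-5-[(1R,2R,3S)-2,6,6-trimethyl-4-oxo-3-(pivaloyloxy)cyclohexyl]penta-2,4-dienoate
Conditions: CF3CO2H, H2O (5 equiv), CH2Cl2, 0 °C
Reagents that add atoms: none
Why: acid hydrolysis of the silyl enol ether by C-protonation at the pivalate-bearing carbon (the β-carbon of the more electron-rich enol ether) should deliver the proton axially, placing the pivalate equatorial and trans to the methyl, which is also the thermodynamic arrangement; no free enolate is formed, so the acyl group cannot migrate.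

Step 7
Reactants: 9 α-pivaloyloxy ketone
Product: 10 ethyl (2E,4E)-5-[(1R,2R,3S,4R)-4-hydroxy-2,6,6-trimethyl-3-(pivaloyloxy)cyclohexyl]-3-methylpenta-2,4-dienoate
Conditions: LiBH(s-Bu)3, THF, −78 °C; AcOH quench at −78 °C
Reagents that add atoms: none
Why: the bulky hydride should attack the ketone equatorially, all the more because the axial methyl of the gem-dimethyl carbon blocks axial attack (as in 3,3,5-trimethylcyclohexanone reductions), giving the axial alcohol cis to the pivalate; the β,β-disubstituted dienoate should not react at −78 °C.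

Step 8
Reactants: 10 hydroxy pivalate dienoate
Product: 11 (2E,4E)-5-[(1R,2R,3S,4R)-3,4-dihydroxy-2,6,6-trimethylcyclohexyl]-3-methylpenta-2,4-dien-1-ol
Conditions: i-Bu2AlH (6 equiv), CH2Cl2, −78 → −20 °C; aqueous potassium sodium tartrate
Reagents that add atoms: none
Why: i-Bu2AlH should reduce the conjugated ester to the allylic alcohol and cleave the pivalate reductively in the same operation, without touching a stereocentre.

Step 9
Reactants: 11 triol
Product: 12 [(2E,4E)-5-[(1R,2R,3S,4R)-3,4-dihydroxy-2,6,6-trimethylcyclohexyl]-3-methylpenta-2,4-dien-1-yl]triphenylphosphonium bromide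
Conditions: Ph3P·HBr (1.1 equiv), MeOH, 0 °C → rt, dark
Reagents that add atoms: triphenylphosphine hydrobromide, [Br-].[PH+](c1ccccc1)(c1ccccc1)c1ccccc1
Why: ionisation of the primary allylic alcohol to the pentadienyl cation and capture by Ph3P at the terminus (the standard C15 Wittig salt formation) should give the E,E salt, while the two non-allylic ring hydroxyls stay inert.

Step 10
Reactants: 12 C15 phosphonium bromide (2.2 equiv); 13 (2E,4E,6E)-2,7-dimethylocta-2,4,6-trienedial
Product: 15 (all-E)-(3R,4S,5R,6R,3′R,4′S,5′R,6′R)-5,6,5′,6′-tetrahydro-β,β-carotene-3,4,3′,4′-tetrol, via C25 monoaldehyde 14 (not isolated)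
Conditions: NaOMe, MeOH/CH2Cl2, 0 °C → rt, Ar, dark; then reflux in EtOH to equilibrate Z isomers to all-E; crystallisation
Reagents that add atoms: none
Why: the double Wittig olefination of the semi-stabilised ylide with the C10 dialdehyde (C15 + C10 + C15) is the standard carotenoid assembly, tolerates free hydroxyls, and its Z isomers at the new double bonds should converge thermally to the all-E polyene.

Step 11
Reactants: 15 tetrol
Product: 17 bis(trimethylammonium) salt of the 4,4′-disulfate, via bis-stannylene acetal 16 (not isolated)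
Conditions: Bu2SnO (2.2 equiv), MeOH/toluene, reflux, then evaporation; Me3N·SO3 (2.4 equiv), 1,4-dioxane/THF, rt, Ar, dark; MeOH; size-exclusion chromatography
Reagents that add atoms: sulfur trioxide–trimethylamine complex, C[N+](C)(C)S(=O)(=O)[O-]; dibutyltin oxide, CCCC[Sn](=O)CCCC (its atoms stay only in 16)
Why: dibutylstannylene acetal activation of a ring cis-1,2-diol makes the equatorial oxygen the nucleophile (regioselective sulfation as on pyranoside cis-diols), and here the axial 3-hydroxyl is further shielded by the syn-axial methyl, so sulfation should occur at O4 and O4′ only.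

Step 12
Reactants: 17 bis(trimethylammonium) disulfate
Product: 18 (all-E)-(3R,4S,5R,6R,3′R,4′S,5′R,6′R)-3,3′-dihydroxy-5,6,5′,6′-tetrahydro-β,β-carotene-4,4′-diyl bis(hydrogen sulfate)
Conditions: sulfonic-acid ion-exchange resin (H+ form), MeOH, 0 °C, short contact, dark
Reagents that add atoms: none
Why: cation exchange on a strongly acidic resin should replace trimethylammonium by protons without cleaving the secondary sulfate esters if contact is short and cold.

**Compound list**
1 | pentane-2,3-dione | CCC(=O)C(C)=O | starting material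
2 | (Z)-4-oxopent-2-en-3-yl pivalate | CC(=O)/C(OC(=O)C(C)(C)C)=C/C | intermediate
3 | (Z)-2-[(triisopropylsilyl)oxy]penta-1,3-dien-3-yl pivalate | C=C(O[Si](C(C)C)(C(C)C)C(C)C)/C(OC(=O)C(C)(C)C)=C/C | intermediate
4 | 3-methylbut-2-enal | CC(C)=CC=O | starting material
5 | (1S,2R)-2,6,6-trimethyl-3-(pivaloyloxy)-4-[(triisopropylsilyl)oxy]cyclohex-3-ene-1-carbaldehyde (cis) | O=C[C@H]1[C@@H](C)C(OC(=O)C(C)(C)C)=C(O[Si](C(C)C)(C(C)C)C(C)C)CC1(C)C | intermediate
6 | (1R,2R)-2,6,6-trimethyl-3-(pivaloyloxy)-4-[(triisopropylsilyl)oxy]cyclohex-3-ene-1-carbaldehyde (trans) | O=C[C@@H]1[C@@H](C)C(OC(=O)C(C)(C)C)=C(O[Si](C(C)C)(C(C)C)C(C)C)CC1(C)C | intermediate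
7 | ethyl (E)-4-(diethoxyphosphoryl)-3-methylbut-2-enoate | CCOC(=O)/C=C(\C)CP(=O)(OCC)OCC | starting material
8 | ethyl (2E,4E)-3-methyl-5-[(1R,2R)-2,6,6-trimethyl-3-(pivaloyloxy)-4-[(triisopropylsilyl)oxy]cyclohex-3-en-1-yl]penta-2,4-dienoate | CCOC(=O)/C=C(C)/C=C/[C@@H]1[C@@H](C)C(OC(=O)C(C)(C)C)=C(O[Si](C(C)C)(C(C)C)C(C)C)CC1(C)C | intermediate
9 | ethyl (2E,4E)-3-methyl-5-[(1R,2R,3S)-2,6,6-trimethyl-4-oxo-3-(pivaloyloxy)cyclohexyl]penta-2,4-dienoate | CCOC(=O)/C=C(C)/C=C/[C@@H]1[C@@H](C)[C@H](OC(=O)C(C)(C)C)C(=O)CC1(C)C | intermediate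
10 | ethyl (2E,4E)-5-[(1R,2R,3S,4R)-4-hydroxy-2,6,6-trimethyl-3-(pivaloyloxy)cyclohexyl]-3-methylpenta-2,4-dienoate | CCOC(=O)/C=C(C)/C=C/[C@@H]1[C@@H](C)[C@H](OC(=O)C(C)(C)C)[C@H](O)CC1(C)C | intermediate
11 | (2E,4E)-5-[(1R,2R,3S,4R)-3,4-dihydroxy-2,6,6-trimethylcyclohexyl]-3-methylpenta-2,4-dien-1-ol | OC/C=C(C)/C=C/[C@@H]1[C@@H](C)[C@H](O)[C@H](O)CC1(C)C | intermediate
12 | [(2E,4E)-5-[(1R,2R,3S,4R)-3,4-dihydroxy-2,6,6-trimethylcyclohexyl]-3-methylpenta-2,4-dien-1-yl]triphenylphosphonium bromide | [Br-].c1ccc(cc1)[P+](c1ccccc1)(c1ccccc1)C/C=C(C)/C=C/[C@@H]1[C@@H](C)[C@H](O)[C@H](O)CC1(C)C | intermediate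
13 | (2E,4E,6E)-2,7-dimethylocta-2,4,6-trienedial | O=C/C(C)=C/C=C/C=C(C)/C=O | starting material
14 | (2E,4E,6E,8E,10E,12E)-13-[(1R,2R,3S,4R)-3,4-dihydroxy-2,6,6-trimethylcyclohexyl]-2,7,11-trimethyltrideca-2,4,6,8,10,12-hexaenal | CC(/C=C/C=C(C)/C=C/[C@@H]1[C@@H](C)[C@H](O)[C@H](O)CC1(C)C)=C\C=C\C=C(C)\C=O | intermediate
15 | (all-E)-(3R,4S,5R,6R,3′R,4′S,5′R,6′R)-5,6,5′,6′-tetrahydro-β,β-carotene-3,4,3′,4′-tetrol | CC(/C=C/C=C(C)/C=C/[C@@H]1[C@@H](C)[C@H](O)[C@H](O)CC1(C)C)=C\C=C\C=C(C)\C=C\C=C(C)\C=C\[C@@H]1[C@@H](C)[C@H](O)[C@H](O)CC1(C)C | intermediate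
16 | 3,4:3′,4′-bis-O-(dibutylstannylene) acetal of 15 | CC(/C=C/C=C(C)/C=C/[C@@H]1[C@@H](C)[C@@H]2O[Sn](CCCC)(CCCC)O[C@@H]2CC1(C)C)=C\C=C\C=C(C)\C=C\C=C(C)\C=C\[C@@H]1[C@@H](C)[C@@H]2O[Sn](CCCC)(CCCC)O[C@@H]2CC1(C)C | intermediate
17 | bis(trimethylammonium) (all-E)-(3R,4S,5R,6R,3′R,4′S,5′R,6′R)-3,3′-dihydroxy-5,6,5′,6′-tetrahydro-β,β-carotene-4,4′-diyl disulfate | CC(/C=C/C=C(C)/C=C/[C@@H]1[C@@H](C)[C@H](OS(=O)(=O)[O-])[C@H](O)CC1(C)C)=C\C=C\C=C(C)\C=C\C=C(C)\C=C\[C@@H]1[C@@H](C)[C@H](OS(=O)(=O)[O-])[C@H](O)CC1(C)C.C[NH+](C)C.C[NH+](C)C | intermediate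
18 | (all-E)-(3R,4S,5R,6R,3′R,4′S,5′R,6′R)-3,3′-dihydroxy-5,6,5′,6′-tetrahydro-β,β-carotene-4,4′-diyl bis(hydrogen sulfate) | CC(/C=C/C=C(C)/C=C/[C@@H]1[C@@H](C)[C@H](OS(=O)(=O)O)[C@H](O)CC1(C)C)=C\C=C\C=C(C)\C=C\C=C(C)\C=C\[C@@H]1[C@@H](C)[C@H](OS(=O)(=O)O)[C@H](O)CC1(C)C | target

**Step count**
Total steps: 12. Longest linear sequence: 12 (from pentane-2,3-dione; 4, 7 and 13 are bought).

**Steps most likely to fail**

Step 3 (proposed new method). What may go wrong: aldol-type 1,2-attack of the silyl dienol ether on the formyl group, silyl transfer to the catalyst that opens a racemic silylium-catalysed pathway, or insufficient endo or facial selectivity on the hindered enal. Fallback with known chemistry, setting out from 3 and 4: the cycloaddition is run without chiral control under HN(SO2CF3)2 catalysis (CH2Cl2, −78 °C), the acid-promoted manifold known for hindered silyloxydienes and β,β-disubstituted acceptors, to give the racemic cis adduct F1. The base of step 4 equilibrates F1 to the racemic trans aldehyde F2. Condensation of F2 with (1R,2R)-N,N′-dimethyl-1,2-diphenylethane-1,2-diamine (MgSO4, CH2Cl2) gives two diastereomeric imidazolidines, the (1R,2R)-ring aminal F3 and the (1S,2S)-ring aminal F4, to be separated by chromatography. Mild hydrolysis of F3 (aqueous citric acid/Et2O) comes back to the route at 6.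

Step 11. What may go wrong: loss of regiocontrol (sulfation of the axial 3-hydroxyl or double sulfation within one ring) and thermal E/Z scrambling of the polyene during stannylene formation. Fallback, setting out from 10, fixes the regiochemistry by protection instead:
- Silylation of the axial 3-hydroxyl (t-BuMe2SiOSO2CF3, 2,6-lutidine, CH2Cl2) gives the silyl ether F5.
- i-Bu2AlH reduces the ester and removes the pivalate to give the diol F6, in which only the ring 4-hydroxyl is free.
- Ph3P·HBr (CH2Cl2, 0 °C) gives the phosphonium salt F7.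
- Double Wittig reaction with 13 under base-free conditions (1,2-epoxybutane, EtOH, reflux, so that no alkoxide can trigger silyl migration) gives the 3,3′-bis-silyl ether F8.
- SO3·pyridine (pyridine/DMF) sulfates the two free 4-hydroxyls to give the bis(pyridinium) salt F9.
- HF·pyridine (THF/pyridine, 0 °C) removes the silyl groups to give the bis(pyridinium) disulfate F10, and the acid resin of step 12 comes back to the route at 18.

Step 4. What may go wrong: unfavourable or incomplete equilibration at the cyclohexene stage (allylic strain between the enol pivalate and the methyl) or base-induced cleavage of the enol ester. Fallback, setting out from 5: the acid hydrolysis of step 6 is applied first and gives the cis keto aldehyde F11, in whose chair the formyl group is axial. Enamine-mediated epimerisation (pyrrolidine/AcOH cat., CH2Cl2), which acts on the aldehyde and not on the α-acyloxy ketone, gives the all-equatorial trans keto aldehyde F12. Horner–Wadsworth–Emmons olefination of F12 with 7 as in step 5 comes back to the route at 9.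

**Further compounds**
F1 | step 3 | racemic cis-2,6,6-trimethyl-3-(pivaloyloxy)-4-[(triisopropylsilyl)oxy]cyclohex-3-ene-1-carbaldehyde (relative configuration drawn) | O=C[C@H]1[C@@H](C)C(OC(=O)C(C)(C)C)=C(O[Si](C(C)C)(C(C)C)C(C)C)CC1(C)C
F2 | step 3 | racemic trans-2,6,6-trimethyl-3-(pivaloyloxy)-4-[(triisopropylsilyl)oxy]cyclohex-3-ene-1-carbaldehyde (relative configuration drawn) | O=C[C@@H]1[C@@H](C)C(OC(=O)C(C)(C)C)=C(O[Si](C(C)C)(C(C)C)C(C)C)CC1(C)C
F3 | step 3 | (3R,4R)-4-[(4R,5R)-1,3-dimethyl-4,5-diphenylimidazolidin-2-yl]-3,5,5-trimethyl-1-[(triisopropylsilyl)oxy]cyclohex-1-en-2-yl pivalate | CN1[C@H](c2ccccc2)[C@@H](c2ccccc2)N(C)C1[C@@H]1[C@@H](C)C(OC(=O)C(C)(C)C)=C(O[Si](C(C)C)(C(C)C)C(C)C)CC1(C)C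
F4 | step 3 | (3S,4S)-4-[(4R,5R)-1,3-dimethyl-4,5-diphenylimidazolidin-2-yl]-3,5,5-trimethyl-1-[(triisopropylsilyl)oxy]cyclohex-1-en-2-yl pivalate | CN1[C@H](c2ccccc2)[C@@H](c2ccccc2)N(C)C1[C@H]1[C@H](C)C(OC(=O)C(C)(C)C)=C(O[Si](C(C)C)(C(C)C)C(C)C)CC1(C)C
F5 | step 11 | ethyl (2E,4E)-5-[(1R,2R,3S,4R)-4-[(tert-butyldimethylsilyl)oxy]-2,6,6-trimethyl-3-(pivaloyloxy)cyclohexyl]-3-methylpenta-2,4-dienoate | CCOC(=O)/C=C(C)/C=C/[C@@H]1[C@@H](C)[C@H](OC(=O)C(C)(C)C)[C@H](O[Si](C)(C)C(C)(C)C)CC1(C)C
F6 | step 11 | (2E,4E)-5-[(1R,2R,3S,4R)-4-[(tert-butyldimethylsilyl)oxy]-3-hydroxy-2,6,6-trimethylcyclohexyl]-3-methylpenta-2,4-dien-1-ol | OC/C=C(C)/C=C/[C@@H]1[C@@H](C)[C@H](O)[C@H](O[Si](C)(C)C(C)(C)C)CC1(C)C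
F7 | step 11 | [(2E,4E)-5-[(1R,2R,3S,4R)-4-[(tert-butyldimethylsilyl)oxy]-3-hydroxy-2,6,6-trimethylcyclohexyl]-3-methylpenta-2,4-dien-1-yl]triphenylphosphonium bromide | [Br-].c1ccc(cc1)[P+](c1ccccc1)(c1ccccc1)C/C=C(C)/C=C/[C@@H]1[C@@H](C)[C@H](O)[C@H](O[Si](C)(C)C(C)(C)C)CC1(C)C
F8 | step 11 | (all-E)-(3R,4S,5R,6R,3′R,4′S,5′R,6′R)-3,3′-bis[(tert-butyldimethylsilyl)oxy]-5,6,5′,6′-tetrahydro-β,β-carotene-4,4′-diol | CC(/C=C/C=C(C)/C=C/[C@@H]1[C@@H](C)[C@H](O)[C@H](O[Si](C)(C)C(C)(C)C)CC1(C)C)=C\C=C\C=C(C)\C=C\C=C(C)\C=C\[C@@H]1[C@@H](C)[C@H](O)[C@H](O[Si](C)(C)C(C)(C)C)CC1(C)C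
F9 | step 11 | bis(pyridinium) salt of the 4,4′-disulfate of F8 | CC(/C=C/C=C(C)/C=C/[C@@H]1[C@@H](C)[C@H](OS(=O)(=O)[O-])[C@H](O[Si](C)(C)C(C)(C)C)CC1(C)C)=C\C=C\C=C(C)\C=C\C=C(C)\C=C\[C@@H]1[C@@H](C)[C@H](OS(=O)(=O)[O-])[C@H](O[Si](C)(C)C(C)(C)C)CC1(C)C.c1cc[nH+]cc1.c1cc[nH+]cc1
F10 | step 11 | bis(pyridinium) (all-E)-(3R,4S,5R,6R,3′R,4′S,5′R,6′R)-3,3′-dihydroxy-5,6,5′,6′-tetrahydro-β,β-carotene-4,4′-diyl disulfate | CC(/C=C/C=C(C)/C=C/[C@@H]1[C@@H](C)[C@H](OS(=O)(=O)[O-])[C@H](O)CC1(C)C)=C\C=C\C=C(C)\C=C\C=C(C)\C=C\[C@@H]1[C@@H](C)[C@H](OS(=O)(=O)[O-])[C@H](O)CC1(C)C.c1cc[nH+]cc1.c1cc[nH+]cc1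
F11 | step 4 | (1S,2R,3S)-2,6,6-trimethyl-4-oxo-3-(pivaloyloxy)cyclohexane-1-carbaldehyde | O=C[C@H]1[C@@H](C)[C@H](OC(=O)C(C)(C)C)C(=O)CC1(C)C
F12 | step 4 | (1R,2R,3S)-2,6,6-trimethyl-4-oxo-3-(pivaloyloxy)cyclohexane-1-carbaldehyde | O=C[C@@H]1[C@@H](C)[C@H](OC(=O)C(C)(C)C)C(=O)CC1(C)C
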